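**Plan**

- The quinone ring of the target is read as an oxidised, mono-O-methylated 5-alkylresorcinol: removing the O–CH3 bond at quinone C5 and then the C4 carbonyl oxygen leads back to 5-docosyl-4-methylbenzene-1,3-diol.
- The ring bond between quinone C2 (methyl-bearing) and C3 (docosyl-bearing) is cut next, together with a C–CO2 bond at C2. These two ring atoms are C2 and C7 of a linear tert-butyl 2-methyl-3,5,7-trioxo ester, whose C3 and C5 carbonyls become the 1,3-related ring oxygens (quinone C1 and C5).
- The chain is cut at C6–C7 (methyl tricosanoate), at C4–C5 (an acetyl unit) and at C2–CH3 (tert-butyl acetoacetate, iodomethane).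
- Forward: C-methylation, γ-acetylation and terminal tricosanoylation join the chain (steps 1–3). The only ring closes in step 4 by aldol addition with decarboxylative aromatisation. Step 5 oxidises the arene to the hydroxyquinone and step 6 methylates its single hydroxyl.
- Stereochemistry: the target has no stereocentre. The C2 centre of the chain intermediates is racemic and, like the two centres of the cyclic aldol adduct, vanishes on aromatisation.

Key step: step 4

**Route**

Step 1
Reactants: 1 tert-butyl acetoacetate (tert-butyl 3-oxobutanoate)
Product: 2 tert-butyl 2-methyl-3-oxobutanoate (racemic)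
Conditions: MeI (1.05 equiv), K2CO3, acetone, reflux
Reagents that add atoms: iodomethane, CI
Why: C-alkylation of the potassium enolate of a β-keto ester (acetoacetic ester alkylation) should give the monomethyl compound, since the weak base and one equivalent of MeI keep double alkylation low and the product can be purified by distillation.

Step 2
Reactants: 2 tert-butyl 2-methyl-3-oxobutanoate; 3 N-methoxy-N-methylacetamide
Product: 4 tert-butyl 2-methyl-3,5-dioxohexanoate (racemic, largely enolised)
Conditions: LiN(i-Pr)2 (2.2 equiv), THF, −78 → 0 °C; then 3, −78 → 0 °C; cold 1 M HCl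
Reagents that add atoms: none
Why: Two equivalents of base should give the C2,C4-dianion, whose more basic terminal C4 carbanion is acylated by the Weinreb amide (γ-acylation of a β-keto ester dianion, Weinreb ketone synthesis); the chelated tetrahedral adduct persists until the quench, so the acidic diketone is not released while dianion is still present.

Step 3
Reactants: 4 tert-butyl 2-methyl-3,5-dioxohexanoate; 5 methyl tricosanoate
Product: 6 tert-butyl 2-methyl-3,5,7-trioxononacosanoate (racemic, keto–enol mixture)
Conditions: LiN(i-Pr)2 (3.3 equiv per 4), THF, 0 °C; then 5 (0.5 equiv), THF, 0 °C → rt; cold 1 M HCl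
Reagents that add atoms: none
Why: Three equivalents of base should give the 2,4,6-trianion, which reacts at its most basic terminal carbon C6 with the ester (Claisen-type acylation of a β-dicarbonyl polyanion); the trianion is used in excess because the more acidic product takes up a further equivalent of base.

Step 4
Reactants: 6 tert-butyl 2-methyl-3,5,7-trioxononacosanoate
Product: 9 5-docosyl-4-methylbenzene-1,3-diol, via cyclic aldol adduct 7 (not isolated), via enedione carboxylic acid 8 (not isolated)
Conditions: Cs2CO3 (2 equiv), THF/MeOH, 0 °C → rt; then solvent removed, CF3CO2H/CH2Cl2 (1:2), rt → 40 °C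
Reagents that add atoms: none
Why: Proposed new method: Cs2CO3 forms the ester- and ketone-stabilised enolate at C2, which adds to the C7 ketone in a 6-(enolexo)-exo-trig aldol closure to give carbocycle 7 with a quaternary C2; 7 is a cyclohexane-1,3-dione, far more acidic than the open-chain diketone, so its caesium enolate should draw the reversible addition forward. CF3CO2H then dehydrates the tertiary carbinol towards C6 and cleaves the tert-butyl ester with loss of 2-methylpropene, and the β-keto acid 8 loses CO2 to a dienol that tautomerises to the aromatic resorcinol 9. The closest known reaction type is the base-then-acid aldol aromatisation of 3,5,7-triketo esters to resorcylates, joined here to the acidolytic decarboxylation of a tert-butyl β-keto ester; the new element is that the donor carbon carries a methyl group, so aromatisation must pass through loss of the carboxyl carbon instead of a C2 hydrogen. The two stereocentres of 7 are transient and are erased on aromatisation, so no stereocontrol is needed. The step needs the C2-to-C7 aldol to win over the C6-to-C1 Claisen closure and over lactone or pyranone formation through oxygen: the tert-butyl ester is a poor acyl acceptor, C2 is the only carbon nucleophile that can reach a ketone through a six-membered ring under carbonate (C4 and C6 cannot, C8 is not acidic enough), and acid is added only after the carbon–carbon bond is made.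

Step 5
Reactants: 9 5-docosyl-4-methylbenzene-1,3-diol
Product: 10 3-docosyl-5-hydroxy-2-methylcyclohexa-2,5-diene-1,4-dione
Conditions: K2NO(SO3)2 (2.5 equiv), aq. KH2PO4, n-Bu4NHSO4 (cat.), CH2Cl2/H2O, rt; dil. HCl
Reagents that add atoms: potassium nitrosodisulfonate K2NO(SO3)2, [K+].[K+].[O]N(S([O-])(=O)=O)S([O-])(=O)=O
Why: In a Teuber oxidation the nitroxide should abstract the phenolic hydrogen and a second equivalent should couple at C6, the only free ring position para to a hydroxyl (the position para to the other hydroxyl carries the methyl group), after which loss of imidodisulfonate gives the 1,4-quinone that keeps the second hydroxyl.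

Step 6
Reactants: 10 3-docosyl-5-hydroxy-2-methylcyclohexa-2,5-diene-1,4-dione
Product: 11 3-docosyl-5-methoxy-2-methylcyclohexa-2,5-diene-1,4-dione (the target)
Conditions: MeOH/CHCl3 (2:1), H2SO4 (cat.), 60 °C
Reagents that add atoms: methanol, CO
Why: Acid-catalysed addition–elimination of methanol at the vinylogous acid carbon (vinylogous Fischer esterification of a 2-hydroxy-1,4-benzoquinone) should give the methyl ether, since only one hydroxyl is present and the 1,4-quinone ether is the thermodynamic product over the 1,2-quinone ether, whose oxygen also lies next to the ring methyl.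

**Compound list**

1 | tert-butyl acetoacetate (tert-butyl 3-oxobutanoate) | CC(=O)CC(=O)OC(C)(C)C | starting material
2 | tert-butyl 2-methyl-3-oxobutanoate (racemic) | CC(=O)C(C)C(=O)OC(C)(C)C | intermediate
3 | N-methoxy-N-methylacetamide | CC(=O)N(C)OC | starting material
4 | tert-butyl 2-methyl-3,5-dioxohexanoate (racemic) | CC(=O)CC(=O)C(C)C(=O)OC(C)(C)C | intermediate
5 | methyl tricosanoate | CCCCCCCCCCCCCCCCCCCCCCC(=O)OC | starting material
6 | tert-butyl 2-methyl-3,5,7-trioxononacosanoate (racemic, epimerisable) | CCCCCCCCCCCCCCCCCCCCCCC(=O)CC(=O)CC(=O)C(C)C(=O)OC(C)(C)C | intermediate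
7 | tert-butyl 2-docosyl-2-hydroxy-1-methyl-4,6-dioxocyclohexane-1-carboxylate (racemic mixture of diastereomers, present as its caesium enolate, not isolated) | CCCCCCCCCCCCCCCCCCCCCCC1(O)CC(=O)CC(=O)C1(C)C(=O)OC(C)(C)C | intermediate
8 | 2-docosyl-1-methyl-4,6-dioxocyclohex-2-ene-1-carboxylic acid (racemic, not isolated) | CCCCCCCCCCCCCCCCCCCCCCC1=CC(=O)CC(=O)C1(C)C(O)=O | intermediate
9 | 5-docosyl-4-methylbenzene-1,3-diol | CCCCCCCCCCCCCCCCCCCCCCc1cc(O)cc(O)c1C | intermediate
10 | 3-docosyl-5-hydroxy-2-methylcyclohexa-2,5-diene-1,4-dione | CCCCCCCCCCCCCCCCCCCCCCC1=C(C)C(=O)C=C(O)C1=O | intermediate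
11 | 3-docosyl-5-methoxy-2-methylcyclohexa-2,5-diene-1,4-dione | CCCCCCCCCCCCCCCCCCCCCCC1=C(C)C(=O)C=C(OC)C1=O | target

**Step count and risks**

Total step count: 6. Longest linear sequence: 6 steps (1 → 11).

Steps most likely to fail:

Step 4 (key step). The aldol addition at the crowded, methyl-bearing C2 may revert before water is lost. The open chain would then meet the acid and close through oxygen to pyranones, or lose the tert-butyl group and CO2 before the ring is made, which removes the activation that directs the closure. The fallback uses known chemistry, sets out from 1 (with 3 and 5) and comes back at 9; the ring methyl is then made from the ester carbon instead of being carried through the cyclisation. The dianion of 1 (LiN(i-Pr)2, THF) would be acetylated with 3 to tert-butyl 3,5-dioxohexanoate F1. Its trianion would be acylated with 5 to tert-butyl 3,5,7-trioxononacosanoate F2. Cs2CO3 in MeOH followed by mild acidification would effect the documented aldol–dehydration of an unsubstituted triketo ester to tert-butyl 2-docosyl-4,6-dihydroxybenzoate F3. Excess LiAlH4 in refluxing THF would reduce the ester to 5-docosyl-4-(hydroxymethyl)benzene-1,3-diol F4. Ionic hydrogenation of this electron-rich benzylic alcohol (Et3SiH, CF3CO2H, CH2Cl2) would give 9.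

Step 3. Trianion formation at the methyl-bearing carbon may be incomplete, the acidic acylation product may quench unreacted trianion by proton transfer, and the poorly soluble long-chain ester may acylate slowly, so that conversion stays low or self-condensation takes over. The fallback avoids polyanions beyond a dianion by an acylketene route; it sets out from 2 (with 5) and comes back at 6. Compound 2 would be converted with acetone, (CF3CO)2O and CF3CO2H into 2,2,5,6-tetramethyl-4H-1,3-dioxin-4-one F5. Its lithium dienolate (LiN(SiMe3)2, THF, −78 °C) would be C-acetylated with acetyl chloride to 2,2,5-trimethyl-6-(2-oxopropyl)-4H-1,3-dioxin-4-one F6. Ester 5 would be turned into N-methoxy-N-methyltricosanamide F7 (MeNHOMe·HCl, i-PrMgCl, THF). The dianion of F6 (LiN(i-Pr)2, THF, −78 °C) would be acylated with F7 to 6-(2,4-dioxohexacosyl)-2,2,5-trimethyl-4H-1,3-dioxin-4-one F8. Heating F8 with tert-butanol in toluene at 110 °C would release acetone and trap the acylketene as 6.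

Step 5. The free resorcinol may be over-oxidised or attacked at C2 between the two hydroxyls, the hydroxyquinone may couple with unreacted resorcinol, and phase transfer of the lipophilic substrate may be slow. The fallback introduces the oxygen through a carbon substituent; it sets out from 9 and comes back at 10. Vilsmeier–Haack formylation (POCl3, DMF, then aqueous NaOAc) should occur at C6, para to one hydroxyl and ortho to the other, to give 2-docosyl-4,6-dihydroxy-3-methylbenzaldehyde F9. Dakin oxidation (H2O2, aqueous NaOH, THF) would give 6-docosyl-5-methylbenzene-1,2,4-triol F10, which air in the alkaline medium (or Ag2O) would oxidise to 10.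

Further compounds
F1 | step 4 | tert-butyl 3,5-dioxohexanoate | CC(=O)CC(=O)CC(=O)OC(C)(C)C
F2 | step 4 | tert-butyl 3,5,7-trioxononacosanoate | CCCCCCCCCCCCCCCCCCCCCCC(=O)CC(=O)CC(=O)CC(=O)OC(C)(C)C
F3 | step 4 | tert-butyl 2-docosyl-4,6-dihydroxybenzoate | CCCCCCCCCCCCCCCCCCCCCCc1cc(O)cc(O)c1C(=O)OC(C)(C)C
F4 | step 4 | 5-docosyl-4-(hydroxymethyl)benzene-1,3-diol | CCCCCCCCCCCCCCCCCCCCCCc1cc(O)cc(O)c1CO
F5 | step 3 | 2,2,5,6-tetramethyl-4H-1,3-dioxin-4-one | CC1=C(C)C(=O)OC(C)(C)O1
F6 | step 3 | 2,2,5-trimethyl-6-(2-oxopropyl)-4H-1,3-dioxin-4-one | CC(=O)CC1=C(C)C(=O)OC(C)(C)O1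
F7 | step 3 | N-methoxy-N-methyltricosanamide | CCCCCCCCCCCCCCCCCCCCCCC(=O)N(C)OC
F8 | step 3 | 6-(2,4-dioxohexacosyl)-2,2,5-trimethyl-4H-1,3-dioxin-4-one | CCCCCCCCCCCCCCCCCCCCCCC(=O)CC(=O)CC1=C(C)C(=O)OC(C)(C)O1
F9 | step 5 | 2-docosyl-4,6-dihydroxy-3-methylbenzaldehyde | CCCCCCCCCCCCCCCCCCCCCCc1c(C)c(O)cc(O)c1C=O
F10 | step 5 | 6-docosyl-5-methylbenzene-1,2,4-triol | CCCCCCCCCCCCCCCCCCCCCCc1c(C)c(O)cc(O)c1O
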